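**Plan**
Retrosynthesis: the C13=C14 enoate is cut back to a C13 methyl ketone (olefination). C6–OH is removed, the ring B enone is transposed (C7=O back to C9=O) and the C11–C16 chain leaves as a 3-oxobutyl carbanion. Ring A is then cut at C1–C10 and C3–C4, which releases a C1–C3 2-sulfonylallyl unit and leaves the methylated isopropenyl epoxide of (S)-carvone.
Forward: ring B is carvone; ring A is closed onto it in one flask (step 3); the chain is then joined at C9, the enone transposed, C6 oxygenated, the C7=C8 alkene set and the enoate finished.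
Enabling feature: C10 and C4 are the two quaternary carbons that both hang on C5. C10 is the α′-carbon of the ring B ketone (C9), and C4 with its CH3/CH2OH pair is the tertiary oxirane carbon of the epoxidised isopropenyl group. Each can be made a carbon nucleophile (enolate; tertiary radical), so ring A is only the three-carbon bridge between them.
Stereochemistry: C5 from (S)-carvone; C10 by alkylation anti to the C5 substituent (trans fusion); C4 in the chair-like radical ring closure; C6 by oxygen transfer anti to the two axial methyls; C9 by axial protonation in the dissolving-metal reduction; 13E by the olefination.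

Key step: step 3

Remark: intermediates carry labdane locants (ring carbons C1–C10; C17 = CH3 on C8, C18 = CH2O on C4, C19 = CH3 on C4, C20 = CH3 on C10; chain C11–C16). "syn" and "anti" refer to the ring face of the C20 methyl group. TBS = tert-butyldimethylsilyl.
Assumption: 2,3-bis(phenylsulfonyl)prop-1-ene, 2-(2-bromoethyl)-2-methyl-1,3-dioxolane and 3-phenyl-2-(phenylsulfonyl)oxaziridine are taken as purchasable.

**Step 1**
Reactants: 1 (S)-(+)-carvone
Product: 2 6-methylcarvone (both C6 epimers)
Conditions: LiN(i-Pr)2, THF, −78 °C; MeI, −78 → 0 °C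
Reagents that add atoms: iodomethane, CI
Why: Kinetic α′-deprotonation of the enone and SN2 methylation of the cross-conjugated lithium enolate (enolate alkylation) should install the future C20 methyl; the new centre is re-enolised in step 3, so its configuration does not matter.

**Step 2**
Reactants: 2 6-methylcarvone
Product: 3 6-methylcarvone 8,9-epoxide (epimers at C6 and at the oxirane carbon)
Conditions: mCPBA, NaHCO3, CH2Cl2, 0 °C
Reagents that add atoms: 3-chloroperoxybenzoic acid, OOC(=O)c1cccc(Cl)c1
Why: Prilezhaev epoxidation should occur only at the electron-rich 1,1-disubstituted alkene and not at the electron-poor enone C=C; the oxirane carbon becomes planar in step 3, so both epimers converge.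

**Step 3**
Reactants: 3 6-methylcarvone 8,9-epoxide; 4 2,3-bis(phenylsulfonyl)prop-1-ene
Product: 6 ring-A-closed keto alcohol (2-phenylsulfonyl; 18-OH), via sulfonylallyl epoxy enone 5 (not isolated)
Conditions: LiN(i-Pr)2, THF, −78 °C; 4, −78 → −30 °C; then Cp2TiCl2 (0.2 equiv), Mn, 2,4,6-collidine·HCl, THF, rt
Reagents that add atoms: none
Why: LiN(i-Pr)2 gives the C10 enolate of 3, which adds to the CH2= terminus of 4 and expels benzenesulfinate (SN2′ allylation), forming C1–C10 on the face anti to the C5 oxiranyl group to give 5. Cp2TiCl (trivalent titanium, turned over by Mn and collidinium chloride) then opens the oxirane by single-electron transfer to the tertiary C4 radical bearing CH2O–Ti, which attacks C3, the unsubstituted terminus of the 2-sulfonylallyl acceptor; the α-sulfonyl radical is reduced and protonated. The closest known reaction types are enolate allylation with 2-sulfonylallyl electrophiles and titanocene-mediated epoxide-opening radical cyclization onto electron-poor alkenes (Giese-type). Ring A closes in the 6-endo-trig mode, because the sulfonyl group on C2 polarises the alkene toward attack at C3 and blocks the 5-exo path. C10 is set by steric approach control (trans ring fusion), and C4 by a chair-like transition state in which the bulky CH2O–Ti arm lies equatorial, away from the C20 methyl, so that CH3-19 ends syn (axial) and CH2OH-18 anti. The step needs cyclization to outrun reduction of the C4 radical, which the low stationary concentration of trivalent titanium and the activated acceptor should secure; the sulfonyl group is a helper that is removed in step 9.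

**Step 4**
Reactants: 6 ring-A-closed keto alcohol
Product: 7 18-O-TBS ether of 6
Conditions: TBSCl, imidazole, DMF, rt
Reagents that add atoms: tert-butyldimethylsilyl chloride, CC(C)(C)[Si](C)(C)Cl
Why: Imidazole-promoted silyl ether formation at the primary alcohol should protect C18–OH against the chromium oxidant of step 6.

**Step 5**
Reactants: 7 18-O-TBS keto sulfone; 8 2-(2-bromoethyl)-2-methyl-1,3-dioxolane
Product: 10 tertiary allylic alcohol at C9, via Grignard reagent 9 (not isolated)
Conditions: 8, Mg, THF, rt; CeCl3, THF, −78 °C; 7, −78 → 0 °C; then H2O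
Reagents that add atoms: none
Why: The organocerium reagent made from Grignard reagent 9 should add 1,2 to the hindered enone carbonyl (carbonyl addition) without enolisation or reduction; the C9 carbinol centre is erased in step 6.

**Step 6**
Reactants: 10 tertiary allylic alcohol
Product: 11 transposed enone (C7=O, C8=C9)
Conditions: pyridinium chlorochromate (C5H5NH[CrO3Cl]), NaOAc, 4 Å MS, CH2Cl2, rt
Reagents that add atoms: pyridinium chlorochromate, [O-][Cr](=O)(=O)Cl.c1cc[nH+]cc1
Why: Babler–Dauben oxidative transposition: the tertiary allylic chromate ester should undergo a 3,3-shift to C7 and be oxidised there, moving the carbonyl to C7 and the alkene to C8=C9.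

**Step 7**
Reactants: 11 transposed enone
Product: 12 6-hydroxy enone (6-OH anti to C20)
Conditions: KN(SiMe3)2, THF, −78 °C; 3-phenyl-2-(phenylsulfonyl)oxaziridine; then H2O
Reagents that add atoms: 3-phenyl-2-(phenylsulfonyl)oxaziridine, O=S(=O)(N1OC1c1ccccc1)c1ccccc1
Why: Kinetic α′-enolisation toward C6 and electrophilic hydroxylation by the N-sulfonyloxaziridine should deliver oxygen to the enolate face anti to the two axial methyl groups (C19, C20), giving the equatorial 6-OH, which is also the more stable epimer of the α-ketol.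

**Step 8**
Reactants: 12 6-hydroxy enone
Product: 13 6,18-bis-O-TBS enone
Conditions: TBSOTf, 2,6-lutidine, CH2Cl2, −78 → 0 °C
Reagents that add atoms: tert-butyldimethylsilyl trifluoromethanesulfonate, CC(C)(C)[Si](C)(C)OS(=O)(=O)C(F)(F)F
Why: Silyl triflate silylation should cap the hindered secondary alcohol so that it is neither acidic nor a leaving group in steps 9–12.

**Step 9**
Reactants: 13 6,18-bis-O-TBS enone
Product: 15 C7 enol triflate, via lithium C7 enolate 14 (not isolated)
Conditions: Li, NH3(l), THF, t-BuOH (1 equiv), −78 °C; isoprene; −NH3; PhNTf2, THF, −78 → 0 °C; then H2O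
Reagents that add atoms: N-phenylbis(trifluoromethanesulfonimide), FC(F)(F)S(=O)(=O)N(c1ccccc1)S(=O)(=O)C(F)(F)F
Why: Dissolving-metal (Birch-type) enone reduction should protonate C9 axially, placing H-9 anti to C20 and the chain equatorial, and give the C7 enolate regiospecifically for trapping as the enol triflate; the same electrons cleave the C2–SO2Ph bond, while the equatorial 6-silyloxy group lies near the nodal plane of the π system and should be retained.

**Step 10**
Reactants: 15 C7 enol triflate
Product: 16 Δ7 alkene (6,18-bis-O-TBS; C13 dioxolane)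
Conditions: Pd(OAc)2 (cat.), PPh3, HCO2H, n-Bu3N, DMF, 60 °C
Reagents that add atoms: none
Why: Palladium-catalysed formate reduction of the enol triflate (oxidative addition to zerovalent palladium, hydride transfer from formate, reductive elimination) should replace OTf by H and leave the C7=C8 double bond where the enolate put it.

**Step 11**
Reactants: 16 Δ7 alkene
Product: 17 C13 methyl ketone (6,18-bis-O-TBS)
Conditions: PPTS, acetone/H2O, 60 °C
Reagents that add atoms: water, O
Why: Acid-catalysed hydrolysis of the dioxolane should free the C13 methyl ketone while both silyl ethers persist under the weakly acidic conditions.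

**Step 12**
Reactants: 17 C13 methyl ketone; 18 trimethyl phosphonoacetate
Product: 19 methyl (13E)-6,18-bis(TBS-oxy)labda-7,13-dien-15-oate
Conditions: NaH, THF, 0 °C → reflux
Reagents that add atoms: none
Why: Horner–Wadsworth–Emmons olefination of the unhindered methyl ketone should give mainly the (13E)-enoate, the ester ending trans to the larger C12 chain; the minor Z isomer is removed by chromatography.

**Step 13**
Reactants: 19 bis-silylated enoate
Product: 20 target, methyl (13E)-6,18-dihydroxylabda-7,13-dien-15-oate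
Conditions: n-Bu4NF, THF, 40 °C; then H2O
Reagents that add atoms: none
Why: Fluoride-induced cleavage of both silyl ethers (desilylation) should release the 6,18-diol without touching the enoate.

**Compound list**
1 | (S)-(+)-carvone, (5S)-2-methyl-5-(prop-1-en-2-yl)cyclohex-2-en-1-one | CC1=CC[C@@H](CC1=O)C(C)=C | starting material
2 | (5S)-2,6-dimethyl-5-(prop-1-en-2-yl)cyclohex-2-en-1-one (6-methylcarvone, both C6 epimers) | O=C1C(C)=CC[C@H](C(C)=C)C1C | intermediate
3 | (5S)-2,6-dimethyl-5-(2-methyloxiran-2-yl)cyclohex-2-en-1-one (epimers at C6 and at the oxirane carbon) | O=C1C(C)=CC[C@H](C2(C)CO2)C1C | intermediate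
4 | 2,3-bis(phenylsulfonyl)prop-1-ene | C=C(CS(=O)(=O)c1ccccc1)S(=O)(=O)c1ccccc1 | starting material
5 | (5S)-2,6-dimethyl-5-(2-methyloxiran-2-yl)-6-[2-(phenylsulfonyl)prop-2-en-1-yl]cyclohex-2-en-1-one, sulfonylallyl group anti to the oxiranyl group, both oxirane epimers | O=C1C(C)=CC[C@H](C2(C)CO2)[C@@]1(C)CC(=C)S(=O)(=O)c1ccccc1 | intermediate
6 | 18-hydroxy-2-(phenylsulfonyl)-11,12,13,14,15,16-hexanorlabd-7-en-9-one: trans-fused (H-5 anti), CH3-19 syn, CH2OH-18 anti, C2 epimers | O=C1C(C)=CC[C@@H]2[C@@](C)(CO)CC(S(=O)(=O)c3ccccc3)C[C@@]12C | intermediate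
7 | 18-(TBS-oxy)-2-(phenylsulfonyl)-11,12,13,14,15,16-hexanorlabd-7-en-9-one, ring stereochemistry as 6 | O=C1C(C)=CC[C@@H]2[C@@](C)(CO[Si](C)(C)C(C)(C)C)CC(S(=O)(=O)c3ccccc3)C[C@@]12C | intermediate
8 | 2-(2-bromoethyl)-2-methyl-1,3-dioxolane | CC1(CCBr)OCCO1 | starting material
9 | [2-(2-methyl-1,3-dioxolan-2-yl)ethyl]magnesium bromide | CC1(CC[Mg]Br)OCCO1 | intermediate
10 | 18-(TBS-oxy)-13,13-(ethylenedioxy)-2-(phenylsulfonyl)-14,15-dinorlabd-7-en-9-ol, ring stereochemistry as 6, C9 configuration of no consequence | CC1(CCC2(O)C(C)=CC[C@@H]3[C@@](C)(CO[Si](C)(C)C(C)(C)C)CC(S(=O)(=O)c4ccccc4)C[C@@]23C)OCCO1 | intermediate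
11 | 18-(TBS-oxy)-13,13-(ethylenedioxy)-2-(phenylsulfonyl)-14,15-dinorlabd-8-en-7-one, ring stereochemistry as 6 | CC1(CCC2=C(C)C(=O)C[C@@H]3[C@@](C)(CO[Si](C)(C)C(C)(C)C)CC(S(=O)(=O)c4ccccc4)C[C@@]23C)OCCO1 | intermediate
12 | 6-hydroxy-18-(TBS-oxy)-13,13-(ethylenedioxy)-2-(phenylsulfonyl)-14,15-dinorlabd-8-en-7-one, 6-OH anti (equatorial) | CC1(CCC2=C(C)C(=O)[C@@H](O)[C@@H]3[C@@](C)(CO[Si](C)(C)C(C)(C)C)CC(S(=O)(=O)c4ccccc4)C[C@@]23C)OCCO1 | intermediate
13 | 6,18-bis(TBS-oxy)-13,13-(ethylenedioxy)-2-(phenylsulfonyl)-14,15-dinorlabd-8-en-7-one, 6-O anti | CC1(CCC2=C(C)C(=O)[C@@H](O[Si](C)(C)C(C)(C)C)[C@@H]3[C@@](C)(CO[Si](C)(C)C(C)(C)C)CC(S(=O)(=O)c4ccccc4)C[C@@]23C)OCCO1 | intermediate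
14 | lithium 6,18-bis(TBS-oxy)-13,13-(ethylenedioxy)-14,15-dinorlabd-7-en-7-olate, H-9 anti, chain syn | CC1(CC[C@@H]2C(C)=C([O-])[C@@H](O[Si](C)(C)C(C)(C)C)[C@@H]3[C@@](C)(CO[Si](C)(C)C(C)(C)C)CCC[C@@]23C)OCCO1.[Li+] | intermediate
15 | 6,18-bis(TBS-oxy)-13,13-(ethylenedioxy)-14,15-dinorlabd-7-en-7-yl trifluoromethanesulfonate, H-9 anti, chain syn | CC1(CC[C@@H]2C(C)=C(OS(=O)(=O)C(F)(F)F)[C@@H](O[Si](C)(C)C(C)(C)C)[C@@H]3[C@@](C)(CO[Si](C)(C)C(C)(C)C)CCC[C@@]23C)OCCO1 | intermediate
16 | 6,18-bis(TBS-oxy)-13,13-(ethylenedioxy)-14,15-dinorlabd-7-ene, all five ring stereocentres as in the target | CC1(CC[C@@H]2C(C)=C[C@@H](O[Si](C)(C)C(C)(C)C)[C@@H]3[C@@](C)(CO[Si](C)(C)C(C)(C)C)CCC[C@@]23C)OCCO1 | intermediate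
17 | 6,18-bis(TBS-oxy)-14,15-dinorlabd-7-en-13-one | CC(=O)CC[C@@H]1C(C)=C[C@@H](O[Si](C)(C)C(C)(C)C)[C@@H]2[C@@](C)(CO[Si](C)(C)C(C)(C)C)CCC[C@@]12C | intermediate
18 | trimethyl phosphonoacetate | COC(=O)CP(=O)(OC)OC | starting material
19 | methyl (13E)-6,18-bis(TBS-oxy)labda-7,13-dien-15-oate | COC(=O)/C=C(\C)CC[C@@H]1C(C)=C[C@@H](O[Si](C)(C)C(C)(C)C)[C@@H]2[C@@](C)(CO[Si](C)(C)C(C)(C)C)CCC[C@@]12C | intermediate
20 | methyl (2E)-5-[(1R,4R,4aS,5S,8aS)-4-hydroxy-5-(hydroxymethyl)-2,5,8a-trimethyl-1,4,4a,5,6,7,8,8a-octahydronaphthalen-1-yl]-3-methylpent-2-enoate | COC(=O)/C=C(\C)CC[C@@H]1C(C)=C[C@@H](O)[C@@H]2[C@@](C)(CO)CCC[C@@]12C | target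

**Totals**
Total steps: 13. Longest linear sequence: 13 steps, from (S)-carvone 1.

**Steps most likely to fail**

Step 3. The tertiary C4 radical may be reduced or disproportionate before it cyclizes, or the chair preference at C4 may be weak. Fallback, from 5 to 6: the flask sequence is split and ring A is closed by a polar route. Compound 5 is isolated after the alkylation stage. BF3·OEt2 (CH2Cl2, −78 °C) induces Meinwald rearrangement of the 2,2-disubstituted oxirane to the α-branched aldehyde F1. DBU (or pyrrolidine as enamine catalyst) then brings about intramolecular Michael addition of the aldehyde enolate to the vinyl sulfone, giving the bicyclic keto aldehyde F2; allylic strain keeps H-5 in the enolate plane, so the formyl group should end equatorial and CH3-19 axial. NaBH4 at −78 °C reduces only the aldehyde and returns the route at 6.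

Step 9. The 6-silyloxy group may be lost reductively, the substrate may be over-reduced, or the enolate may be trapped incompletely in the presence of the lithium bases formed. Fallback, from 13 to 16: hydrogen is brought to C9 by palladium instead of by dissolving metal. Luche reduction (NaBH4, CeCl3·7H2O, MeOH) should give the allylic alcohol F7 by axial hydride attack (7-OH syn to C20). Formylation (HCO2H, Ac2O, pyridine) gives the allylic formate F8. Pd(OAc)2/n-Bu3P (THF, reflux) then effects formate hydrogenolysis with allylic transposition: palladium enters anti to the formate and hands hydride to C9 on its own face (anti to C20), giving the sulfonyl alkene F9. Sodium amalgam (Na/Hg, Na2HPO4, MeOH) removes the sulfone and returns the route at 16.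

Step 7. Enolisation at the hindered C6 may be slow (the axial C6–H lies under two methyl groups), so that γ-deprotonation competes, or oxygen transfer may lack face selectivity. Fallback, from 11 to 16: C6 is oxygenated only after the C7=C8 alkene is in place. Li/NH3 then PhNTf2 converts 11 to the enol triflate F3 (sulfone cleaved, H-9 set). Pd(OAc)2/PPh3/HCO2H/n-Bu3N gives the alkene F4. CrO3/3,5-dimethylpyrazole (CH2Cl2, −20 °C) oxidises the allylic C6 methylene to the enone F5. Equilibrating Meerwein–Ponndorf–Verley reduction (Al(OiPr)3, i-PrOH, reflux) should give the more stable equatorial alcohol F6, whereas simple hydride reagents are expected to attack from the open face and give the axial epimer. TBSOTf/2,6-lutidine then gives 16.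

**Further compounds**
F1 | step 3 | 2-{(1R)-2,4-dimethyl-3-oxo-2-[2-(phenylsulfonyl)prop-2-en-1-yl]cyclohex-4-en-1-yl}propanal (epimers at the aldehyde α-carbon) | O=C1C(C)=CC[C@H](C(C)C=O)[C@@]1(C)CC(=C)S(=O)(=O)c1ccccc1
F2 | step 3 | 9-oxo-2-(phenylsulfonyl)-11,12,13,14,15,16-hexanorlabd-7-en-18-al, ring stereochemistry as 6 | O=C1C(C)=CC[C@@H]2[C@@](C)(C=O)CC(S(=O)(=O)c3ccccc3)C[C@@]12C
F3 | step 7 | 18-(TBS-oxy)-13,13-(ethylenedioxy)-14,15-dinorlabd-7-en-7-yl trifluoromethanesulfonate | CC1(CC[C@@H]2C(C)=C(OS(=O)(=O)C(F)(F)F)C[C@@H]3[C@@](C)(CO[Si](C)(C)C(C)(C)C)CCC[C@@]23C)OCCO1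
F4 | step 7 | 18-(TBS-oxy)-13,13-(ethylenedioxy)-14,15-dinorlabd-7-ene | CC1(CC[C@@H]2C(C)=CC[C@@H]3[C@@](C)(CO[Si](C)(C)C(C)(C)C)CCC[C@@]23C)OCCO1
F5 | step 7 | 18-(TBS-oxy)-13,13-(ethylenedioxy)-14,15-dinorlabd-7-en-6-one | CC1(CC[C@@H]2C(C)=CC(=O)[C@@H]3[C@@](C)(CO[Si](C)(C)C(C)(C)C)CCC[C@@]23C)OCCO1
F6 | step 7 | 18-(TBS-oxy)-13,13-(ethylenedioxy)-14,15-dinorlabd-7-en-6-ol, 6-OH anti (equatorial) | CC1(CC[C@@H]2C(C)=C[C@@H](O)[C@@H]3[C@@](C)(CO[Si](C)(C)C(C)(C)C)CCC[C@@]23C)OCCO1
F7 | step 9 | 6,18-bis(TBS-oxy)-13,13-(ethylenedioxy)-2-(phenylsulfonyl)-14,15-dinorlabd-8-en-7-ol, 7-OH syn | CC1(CCC2=C(C)[C@H](O)[C@@H](O[Si](C)(C)C(C)(C)C)[C@@H]3[C@@](C)(CO[Si](C)(C)C(C)(C)C)CC(S(=O)(=O)c4ccccc4)C[C@@]23C)OCCO1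
F8 | step 9 | 6,18-bis(TBS-oxy)-13,13-(ethylenedioxy)-2-(phenylsulfonyl)-14,15-dinorlabd-8-en-7-yl formate, 7-O syn | CC1(CCC2=C(C)[C@H](OC=O)[C@@H](O[Si](C)(C)C(C)(C)C)[C@@H]3[C@@](C)(CO[Si](C)(C)C(C)(C)C)CC(S(=O)(=O)c4ccccc4)C[C@@]23C)OCCO1
F9 | step 9 | 6,18-bis(TBS-oxy)-13,13-(ethylenedioxy)-2-(phenylsulfonyl)-14,15-dinorlabd-7-ene, H-9 anti | CC1(CC[C@@H]2C(C)=C[C@@H](O[Si](C)(C)C(C)(C)C)[C@@H]3[C@@](C)(CO[Si](C)(C)C(C)(C)C)CC(S(=O)(=O)c4ccccc4)C[C@@]23C)OCCO1
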